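**Assumptions.** Ring A atoms are cited in the chromone numbering of 24 (C4a, C5, C6, C7, C8, C8a) throughout, also in open-chain precursors. Lithium enolates made in situ are treated as reactive forms of their numbered parents and are not numbered. The two methine carbons of 9 are each alpha to carbonyl groups and epimerise freely, so 9 is formulated without stereodescriptors.

## Structural features

Eryvarin F (24) is an achiral 3-aryloxychromone: benzene ring A is fused to 4-pyranone ring C, and ring B, a 2,4-dihydroxyphenyl group, is bound to C3 through an ether oxygen and not through a carbon–carbon bond. Ring A is pentasubstituted: prenyl chains at C6 and C8 flank the free 7-hydroxyl, C8a carries the pyranone oxygen, C4a carries the carbonyl carbon C4, and only C5 bears hydrogen. The molecule has no stereocentres, so no neighbouring stereocentres have to be related; the only stereochemical point is that the two labile methine centres of the open-chain precursor disappear on aromatisation. The fragile parts are the two trisubstituted side-chain alkenes ortho to a phenol (cyclisation to dimethylchromans in strong acid, no hydrogenation, no strong Lewis acids or electrophilic halogen), the oxidation-prone, electron-rich ring B, and the chromone C2 position, which is opened by hard nucleophiles. The real difficulty is the regiodefined assembly of the crowded ring A, with two oxygens and two identical chains in alternation, together with the aryl–O–C3 ether, which the usual isoflavone logic does not provide. The key step exploits the fact that O8a, O7 and the carboxyl-level carbon C4 on C4a form a resorcylate pattern, that is, a folded polyketide chain in which C4, C8a, C7 and C5 are carbonyl carbons and C4a, C8 and C6 are enolisable carbons. Ring A can therefore be closed through the C4a–C5 bond by an aldol reaction, with each prenyl group placed beforehand on an enolisable chain carbon and with C4/C8a masked as a dioxinone that later supplies C4 and O1 of ring C.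

## Logic of the disconnections

**24 to 23.** The three phenolic O–H bonds are traced back to O–CH2OCH3 bonds. The ring B hydroxyls have to be masked through enolate and formamide-acetal chemistry and O7 has to be masked for the acyl transfer; one group type for all three allows a single unmasking. The demand on the forward step is an acid cleavage mild enough to spare prenyl groups ortho to a phenol.

**23 to 21.** The O1–C2 and C2–C3 bonds are cut and C2 is removed as a one-carbon electrophile at the formic acid oxidation level. This removes ring C and leaves an aryl aryloxymethyl ketone with a free ortho-hydroxyl, the classical precursor of 3-aryloxychromones. The forward step needs an acidic methylene in 21 and requires that the only free hydroxyl be the one that becomes O1.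

**21 to 12 and 19.** The C4–C3 bond is cut. C4 is already at the carboxyl level in 12 as an activated acylal, and C3 is the alpha carbon of an aryloxyacetic acid, so ring B arrives with its ether oxygen in place and no C3–O bond has to be made on a chromone. The carboxyl group of 19 serves as a removable activating group that is lost as carbon dioxide. An ionic acyl transfer is preferred over a pericyclic opening of 12 to an ortho-quinone ketene, because benzo-fused dioxinones cyclorevert only on irradiation or at temperatures far above those of simple dioxinones, which suits neither the prenyl groups nor an enamine partner. The demand is an electrophilic carbonyl in 12, hence the masked O7, and two equivalents of the dianion of 19.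

**19 to 16 and 17, 16 to 14, 14 to 13.** The O–CH2 bond of 19 is cut to a phenol and a bromoacetate. The aryl C–O bond of 16 is cut by a retro-Baeyer–Villiger step to the aldehyde 14, which is the bis-protected form of the cheap 13. This gives the 1,2,4-trioxygenated ring B with the three oxygens differentiated from the start. The demand is aryl migration, not hydride migration, in the oxidation, which the two donor substituents secure.

**12 to 11.** The O7–C bond of the protecting group is cut. The free phenol of 11 would give a para-phenoxide under the basic conditions of the acyl transfer and deactivate the carbonyl, so it is capped.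

**11 to 9 (key disconnection).** The C4a–C5 bond is cut and water is added back across C5–C6, which opens ring A to a keto-dioxinone aldehyde. The gain is the largest of the route: a pentasubstituted benzene becomes an open chain whose substituents sit on ordinary enolisable carbons. Three points sharpen the design of 9:
- 9 is a mixture of two racemic diastereomers and several enol tautomers, so no configuration is assigned.
- 9 is a 2-alkyl-3-oxoaldehyde and is released from its acetal only immediately before use.
- The base must be a non-nucleophilic amine in an aprotic solvent, because alkoxide or carbonate in an alcohol would remove the formyl carbon by retro-Claisen cleavage.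

**9 to 8.** The aldehyde is traced to its dimethyl acetal, so that the most electrophilic carbon of the chain stays masked through all enolate steps. The demand is a hydrolysis mild enough for the dioxinone and the alkenes.

**8 to 3 and 6 (through 7).** The C7–C8 bond is cut between the gamma carbon of a dioxinone dienolate and an acyl donor. Both halves then carry one prenyl group each and are of similar size. The demand is C-acylation at the gamma carbon by a branched acyl donor that is activated without acid.

**3 to 1 and 2; 6 to 5 to 4 and 2.** The C–C bonds between each prenyl group and its enolisable carbon are cut. Both prenyl groups then come from the same bromide by simple enolate alkylation, and the starting materials are commodity chemicals. The demand is gamma selectivity for the dienolate of 1 and an alkylation of the enolate of 4 that is faster than loss of methoxide.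

## Other disconnections considered

**Alternative 1:** The cut goes through the two side-chain double bonds of the prenyl groups. The bis(methoxymethyl) ether A1 of 24 is traced to the 6,8-diallyl chromone A2, whose allyl groups go back to O7 by two successive O-allylation and aromatic Claisen rearrangement cycles, first to C8 and then, with C8 blocked, to C6. In the forward key step A2 undergoes twofold cross-metathesis with 2-methylbut-2-ene A3 as solvent under the second-generation Grubbs catalyst RuCl2(=CHPh)(PCy3)(H2IMes); no ring closes.
- In its favour: ring A is never constructed but taken from a resorcinol-type core. The acid-sensitive prenyl groups appear one step before the end, so the chromone may be built with acidic or Lewis-acidic classics. The metathesis tolerates free phenols, MOM ethers and the chromone, and A1 has only two MOM groups left to remove.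
- Against it here: the side-chain positions rest on the inherent ortho preference of the rearrangement and not on construction. The second rearrangement must be forced into the less reactive C6 at high temperature, where ortho-allylphenols may cyclise or the allyl groups may move into conjugation. Four operations place two three-carbon units, and both metathesis events must go to completion, since mixed allyl/prenyl products and propenyl isomers would be hard to remove.
- Comparison: on structure the chosen plan is the more secure, because C6 and C8 are fixed by the alkylation sites of an open chain. The alternative is the better on one point: it never handles a labile open-chain tricarbonyl compound and takes no prenyl group through enolate or acid steps. On mechanism it replaces ionic enolate chemistry by two sigmatropic shifts and a metal-carbene exchange, each a mature reaction. On step economy the two plans should be about equal.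

**Alternative 2:** The cut goes through the C8a–C8 and C6–C7 bonds, dividing ring A into the four-carbon unit C8a–C4a–C5–C6 of the 2-prenylcyclobutenone A5 and the two-carbon unit C8–C7 of the prenyl-substituted siloxyalkyne A6. In the forward key step (Danheiser benzannulation) heating opens A5 to a vinylketene, which adds to A6 in a regioselective [2+2] cycloaddition. Four-electron opening of the resulting vinylcyclobutenone, six-electron electrocyclisation and tautomerisation then give phenol A4.
- In its favour: two ring bonds and the whole substitution pattern arise in one neutral thermal operation, the regiochemistry follows from the polarity of the ynol ether, and the C8a hydroxyl and the silylated O7 emerge differentiated.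
- Against it here: A4 lacks the carboxyl-level carbon C4 on C4a. An ortho-acylation of an electron-rich, doubly prenylated phenol must follow, and the usual Friedel–Crafts, Fries or Hoesch conditions are those the prenyl groups tolerate least. A5 is a strained, volatile enone and A6 a hydrolytically labile ynol ether, each needing several steps.
- Comparison: on structure the alternative is the equal of the chosen plan in regiocontrol and oxygen differentiation, but it delivers ring A one carbon short, whereas the chosen key step produces C4 at the right oxidation level inside the dioxinone. On mechanism the pericyclic cascade is the better, since it needs neither base nor acid and has no competing heterocyclisation. On step economy it is the poorer, because of the syntheses of A5 and A6 and the extra operations for C4 and ring C.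

**Alternative 3:** The cut goes through C5–C6 and C4a–C8a. C6, C7, C8 and C8a come from the doubly prenylated bis(silyloxy) diene A8, a masked acetoacetate, and C5, C4a, C4, C3 and ring B come from the terminal ynone A9. In the forward key step the nucleophilic terminus of A8 adds to the alkyne carbon beta to the carbonyl of A9, the second bond closes ring A in a Diels–Alder or stepwise Michael/Claisen sense, and elimination of a silyl methyl ether with desilylation aromatises the ring to the ketone A7.
- In its favour: A7 is the O7-unprotected counterpart of 21, so one convergent step delivers ring A together with C4, C3 and the ether-linked ring B, and ring C then needs only the one-carbon closure. Like the chosen plan, it places both prenyl groups by enolate alkylation of an acetoacetate-type chain.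
- Against it here: A8 is substituted at both reacting termini and at its second carbon, which slows ring closure and favours open-chain conjugate adducts. Terminal ynones such as A9 polymerise and add nucleophiles readily, the geometry of the tetrasubstituted diene must be controlled, and the free 7-hydroxyl of A7 is exposed to O-methylation by formamide acetals in the ring C closure.
- Comparison: on structure both plans derive ring A from a polyketide-like chain and are equal in regiochemical logic. On step economy the alternative is the better, since it saves the separate attachment of C3 and ring B (step 11) and the O7 protection (step 7). On mechanism the chosen closure is intramolecular, six-membered and belongs to an established class, whereas the intermolecular union of a hindered diene with a sensitive ynone carries the larger risk in the key step itself.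

Key step: step 6

## Route

Step 1
Reactants: 1 2,2,6-trimethyl-4H-1,3-dioxin-4-one; 2 prenyl bromide (1-bromo-3-methylbut-2-ene)
Product: 3 2,2-dimethyl-6-(4-methylpent-3-en-1-yl)-4H-1,3-dioxin-4-one
Conditions: LiN(iPr)2 (1.1 equiv), THF/DMPU, −78 °C; then 2, −78 → −20 °C
Reagents that add atoms: none
Why: Kinetic deprotonation of the vinylogous ester gives the lithium dienolate, which in the presence of a polar cosolvent alkylates reactive allylic halides at the exocyclic gamma carbon (vinylogous enolate alkylation, SN2 at the primary carbon of 2); the dioxinone ring is inert at low temperature.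

Step 2
Reactants: 4 methyl 3,3-dimethoxypropanoate; 2 prenyl bromide
Product: 5 methyl 2-(dimethoxymethyl)-5-methylhex-4-enoate (racemic)
Conditions: LiN(iPr)2 (1.05 equiv), THF, −78 °C; then 2, DMPU, −78 → −30 °C
Reagents that add atoms: none
Why: Ester enolate alkylation; at −78 °C the enolate of the beta,beta-dialkoxy ester should be trapped by the reactive allylic bromide faster than it expels methoxide. The new stereocentre is racemic and is erased in step 6.

Step 3
Reactants: 5 methyl 2-(dimethoxymethyl)-5-methylhex-4-enoate
Product: 6 2-(dimethoxymethyl)-5-methylhex-4-enoic acid (racemic)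
Conditions: LiOH·H2O, THF/MeOH/H2O, rt; 1 M HCl to pH 4, 0 °C
Reagents that add atoms: lithium hydroxide, [Li+].[OH-]
Why: Saponification of the methyl ester by acyl–oxygen cleavage; acetal and alkene are inert to hydroxide, and the cold, weakly acidic work-up keeps the acetal intact.

Step 4
Reactants: 6 2-(dimethoxymethyl)-5-methylhex-4-enoic acid; 3 2,2-dimethyl-6-(4-methylpent-3-en-1-yl)-4H-1,3-dioxin-4-one
Product: 8 6-[4,4-dimethoxy-1,3-bis(3-methylbut-2-en-1-yl)-2-oxobutyl]-2,2-dimethyl-4H-1,3-dioxin-4-one (diastereomer mixture), via acyl imidazolide 7 (not isolated)
Conditions: 6, CDI (1.05 equiv), THF, rt; separately 3 (2.2 equiv), LiN(SiMe3)2 (3.3 equiv), THF, −78 °C; add the solution of 7, −78 → −30 °C; AcOH quench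
Reagents that add atoms: none
Why: CDI turns 6 into acyl imidazolide 7 under neutral conditions that spare the acetal, and the lithium dienolate of 3 then undergoes crossed Claisen C-acylation at its gamma carbon, the established mode for dioxinone dienolates with acyl imidazolides. One extra equivalent of amide base takes up the imidazole set free by CDI, and the second equivalent of dienolate deprotonates the acidic methine of 8, which also shields it from further attack; excess 3 is recovered.

Step 5
Reactants: 8 6-[4,4-dimethoxy-1,3-bis(3-methylbut-2-en-1-yl)-2-oxobutyl]-2,2-dimethyl-4H-1,3-dioxin-4-one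
Product: 9 6-[1,3-bis(3-methylbut-2-en-1-yl)-2,4-dioxobutyl]-2,2-dimethyl-4H-1,3-dioxin-4-one, also named 2-[2-(2,2-dimethyl-4-oxo-4H-1,3-dioxin-6-yl)-5-methylhex-4-enoyl]-5-methylhex-4-enal (diastereomer and enol mixture; used crude)
Conditions: 1 M aq. HCl, THF, 0 °C → rt; extract, dry (Na2SO4), use at once
Reagents that add atoms: water, O
Why: Acid-catalysed acetal hydrolysis, assisted by the neighbouring enolisable ketone and driven by formation of the chelated hydroxymethylene enol. The dioxinone and the trisubstituted alkenes should tolerate dilute aqueous acid at or below room temperature.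

Step 6
Reactants: 9 6-[1,3-bis(3-methylbut-2-en-1-yl)-2,4-dioxobutyl]-2,2-dimethyl-4H-1,3-dioxin-4-one
Product: 11 7-hydroxy-2,2-dimethyl-6,8-bis(3-methylbut-2-en-1-yl)-4H-1,3-benzodioxin-4-one, via cyclic aldol adduct 10 (not isolated)
Conditions: Et3N (3 equiv), CH2Cl2 (0.02 M), 0 °C → rt; aq. NaH2PO4 work-up
Reagents that add atoms: none
Why: Et3N reversibly removes the C8 proton, which is alpha to the C7 ketone and vinylogously alpha to the dioxinone carbonyl, and gives an extended enolate delocalised over O7, C8, C8a, C4a and the dioxinone carbonyl. Of its two carbon termini only C4a can reach C5, so the C4a–C5 bond forms by a 6-(enolexo)-exo-trig aldol addition to the aldehyde (or, from the enol tautomer, by conjugate addition to the hydroxymethylene carbon), giving 10. E1cB loss of water across C5–C6 and enolisation of the C7 ketone through the C8 proton then aromatise ring A irreversibly, which draws every diastereomer and tautomer of 9 into one achiral product. The closest known reaction type is the amine- or carbonate-mediated aldol aromatisation of diketo-dioxinones to resorcylates; the aldehyde terminus used here is a stronger electrophile than the ketones of that class. No stereocentre is formed, and the two labile methine centres become sp2 carbons. The step needs carbocyclisation to outrun two processes: addition of an enol oxygen to C8a with opening of the dioxinone to a 4-pyranone, and retro-Claisen loss of the formyl carbon. A non-nucleophilic amine in an aprotic solvent without alkoxide, hydroxide or acid secures this, as does the substrate geometry, in which the C4a=C8a double bond holds the chain cis to the C4a hydrogen. Deprotonation at the more acidic C6 gives an unreactive enolate, but it is reversible and only costs rate; high dilution suppresses intermolecular aldol reactions.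

Step 7
Reactants: 11 7-hydroxy-2,2-dimethyl-6,8-bis(3-methylbut-2-en-1-yl)-4H-1,3-benzodioxin-4-one
Product: 12 7-(methoxymethoxy)-2,2-dimethyl-6,8-bis(3-methylbut-2-en-1-yl)-4H-1,3-benzodioxin-4-one
Conditions: MOMCl, iPr2NEt, CH2Cl2, 0 °C → rt
Reagents that add atoms: chloromethyl methyl ether (MOMCl), COCCl
Why: O-Alkylation of the acidic para-acyl phenol with a chloromethyl ether (Williamson type); the small electrophile should reach the hydroxyl between the two prenyl groups. The ether prevents formation of a deactivating para-phenoxide in step 11 and leaves with the ring B ethers in step 13.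

Step 8
Reactants: 13 2,4-dihydroxybenzaldehyde
Product: 14 2,4-bis(methoxymethoxy)benzaldehyde
Conditions: MOMCl (3 equiv), iPr2NEt (4 equiv), CH2Cl2, 0 → 40 °C
Reagents that add atoms: chloromethyl methyl ether (MOMCl), COCCl
Why: Double O-alkylation with a chloromethyl ether; excess reagent and gentle warming should also convert the hydrogen-bonded 2-hydroxyl.

Step 9
Reactants: 14 2,4-bis(methoxymethoxy)benzaldehyde
Product: 16 2,4-bis(methoxymethoxy)phenol, via aryl formate 15 (not isolated)
Conditions: mCPBA, CH2Cl2, 0 °C → rt; then K2CO3 (cat.), MeOH, rt
Reagents that add atoms: 3-chloroperoxybenzoic acid (mCPBA), OOC(=O)c1cccc(Cl)c1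
Why: Baeyer–Villiger (Dakin-type) oxidation, in which the electron-rich aryl group migrates in preference to hydrogen to give formate 15, followed by transesterification with methanol. The oxygen introduced here becomes the ether oxygen on C3 of the target.

Step 10
Reactants: 16 2,4-bis(methoxymethoxy)phenol; 17 ethyl bromoacetate
Product: 19 [2,4-bis(methoxymethoxy)phenoxy]acetic acid, via ethyl ester 18 (not isolated)
Conditions: K2CO3, DMF, rt; then LiOH, H2O/MeOH, rt; 1 M HCl to pH 3, 0 °C
Reagents that add atoms: lithium hydroxide, [Li+].[OH-]
Why: Williamson ether synthesis of the phenoxide with the alpha-bromo ester, then saponification in the same flask. MOM ethers are stable to base and to a brief cold acidification.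

Step 11
Reactants: 12 7-(methoxymethoxy)-2,2-dimethyl-6,8-bis(3-methylbut-2-en-1-yl)-4H-1,3-benzodioxin-4-one; 19 [2,4-bis(methoxymethoxy)phenoxy]acetic acid
Product: 21 2-[2,4-bis(methoxymethoxy)phenoxy]-1-[2-hydroxy-4-(methoxymethoxy)-3,5-bis(3-methylbut-2-en-1-yl)phenyl]ethan-1-one, via beta-keto acid 20 (not isolated)
Conditions: 19 (2.2 equiv), LiN(iPr)2 (4.4 equiv), THF, −78 → 0 °C; then 12, −78 → −20 °C; 1 M HCl to pH 3–4, 0 °C; EtOAc, 45 °C
Reagents that add atoms: none
Why: Claisen-type acylation of a carboxylic acid dianion by an activated ester: the carbanion adds to the acylal carbonyl of 12, and the tetrahedral intermediate collapses with loss of acetone and release of the C8a phenoxide. The second equivalent of dianion converts the adduct into its enolate and so blocks over-addition. Mild acidification gives beta-keto acid 20, which decarboxylates on gentle warming through the usual cyclic transition state; unlike an ester, the carboxylate cannot lactonise onto the liberated phenoxide.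

Step 12
Reactants: 21 2-[2,4-bis(methoxymethoxy)phenoxy]-1-[2-hydroxy-4-(methoxymethoxy)-3,5-bis(3-methylbut-2-en-1-yl)phenyl]ethan-1-one
Product: 23 3-[2,4-bis(methoxymethoxy)phenoxy]-7-(methoxymethoxy)-6,8-bis(3-methylbut-2-en-1-yl)-4H-chromen-4-one, via enaminone 22 (not isolated)
Conditions: Me2NCH(OMe)2 (3 equiv), toluene, 85 °C; then AcOH (cat.), 60 °C
Reagents that add atoms: N,N-dimethylformamide dimethyl acetal, COC(OC)N(C)C
Why: Condensation of the active methylene with the formamide acetal gives enaminone 22; the ortho-hydroxyl then adds to its beta carbon and dimethylamine is eliminated, closing ring C (enaminone route to chromones, standard for 3-aryloxychromones and isoflavones). The only free hydroxyl is the chelated one that becomes O1, so O-methylation by the reagent should not interfere.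

Step 13
Reactants: 23 3-[2,4-bis(methoxymethoxy)phenoxy]-7-(methoxymethoxy)-6,8-bis(3-methylbut-2-en-1-yl)-4H-chromen-4-one
Product: 24 eryvarin F, 3-(2,4-dihydroxyphenoxy)-7-hydroxy-6,8-bis(3-methylbut-2-en-1-yl)-4H-chromen-4-one
Conditions: HCl (about 1 M in MeOH), 0 °C → rt
Reagents that add atoms: none
Why: Acid-catalysed transacetalisation of the three MOM ethers to methanol; low acid strength and temperature should keep the ortho-prenyl phenol from cyclising to a dimethylchroman and leave the chromone intact.

## Compound list

1 | 2,2,6-trimethyl-4H-1,3-dioxin-4-one | CC1=CC(=O)OC(C)(C)O1 | starting material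
2 | prenyl bromide (1-bromo-3-methylbut-2-ene) | CC(C)=CCBr | starting material
3 | 2,2-dimethyl-6-(4-methylpent-3-en-1-yl)-4H-1,3-dioxin-4-one | CC(C)=CCCC1=CC(=O)OC(C)(C)O1 | intermediate
4 | methyl 3,3-dimethoxypropanoate | COC(=O)CC(OC)OC | starting material
5 | methyl 2-(dimethoxymethyl)-5-methylhex-4-enoate (racemic) | COC(=O)C(CC=C(C)C)C(OC)OC | intermediate
6 | 2-(dimethoxymethyl)-5-methylhex-4-enoic acid (racemic) | OC(=O)C(CC=C(C)C)C(OC)OC | intermediate
7 | 1-[2-(dimethoxymethyl)-5-methylhex-4-enoyl]-1H-imidazole (racemic, not isolated) | COC(OC)C(CC=C(C)C)C(=O)n1ccnc1 | intermediate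
8 | 6-[4,4-dimethoxy-1,3-bis(3-methylbut-2-en-1-yl)-2-oxobutyl]-2,2-dimethyl-4H-1,3-dioxin-4-one (diastereomer mixture) | COC(OC)C(CC=C(C)C)C(=O)C(CC=C(C)C)C1=CC(=O)OC(C)(C)O1 | intermediate
9 | 6-[1,3-bis(3-methylbut-2-en-1-yl)-2,4-dioxobutyl]-2,2-dimethyl-4H-1,3-dioxin-4-one (diastereomer and enol mixture, no configuration assigned) | CC(C)=CCC(C=O)C(=O)C(CC=C(C)C)C1=CC(=O)OC(C)(C)O1 | intermediate
10 | 5-hydroxy-2,2-dimethyl-6,8-bis(3-methylbut-2-en-1-yl)-5,6-dihydro-4H-1,3-benzodioxine-4,7(8H)-dione (isomer mixture, not isolated) | CC1(C)OC(=O)C2=C(O1)C(CC=C(C)C)C(=O)C(CC=C(C)C)C2O | intermediate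
11 | 7-hydroxy-2,2-dimethyl-6,8-bis(3-methylbut-2-en-1-yl)-4H-1,3-benzodioxin-4-one | CC1(C)OC(=O)c2cc(CC=C(C)C)c(O)c(CC=C(C)C)c2O1 | intermediate
12 | 7-(methoxymethoxy)-2,2-dimethyl-6,8-bis(3-methylbut-2-en-1-yl)-4H-1,3-benzodioxin-4-one | CC1(C)OC(=O)c2cc(CC=C(C)C)c(OCOC)c(CC=C(C)C)c2O1 | intermediate
13 | 2,4-dihydroxybenzaldehyde | O=Cc1ccc(O)cc1O | starting material
14 | 2,4-bis(methoxymethoxy)benzaldehyde | COCOc1ccc(C=O)c(OCOC)c1 | intermediate
15 | 2,4-bis(methoxymethoxy)phenyl formate (not isolated) | COCOc1ccc(OC=O)c(OCOC)c1 | intermediate
16 | 2,4-bis(methoxymethoxy)phenol | COCOc1ccc(O)c(OCOC)c1 | intermediate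
17 | ethyl bromoacetate | CCOC(=O)CBr | starting material
18 | ethyl [2,4-bis(methoxymethoxy)phenoxy]acetate (not isolated) | CCOC(=O)COc1ccc(OCOC)cc1OCOC | intermediate
19 | [2,4-bis(methoxymethoxy)phenoxy]acetic acid | OC(=O)COc1ccc(OCOC)cc1OCOC | intermediate
20 | 2-[2,4-bis(methoxymethoxy)phenoxy]-3-[2-hydroxy-4-(methoxymethoxy)-3,5-bis(3-methylbut-2-en-1-yl)phenyl]-3-oxopropanoic acid (racemic, not isolated) | COCOc1ccc(OC(C(=O)O)C(=O)c2cc(CC=C(C)C)c(OCOC)c(CC=C(C)C)c2O)c(OCOC)c1 | intermediate
21 | 2-[2,4-bis(methoxymethoxy)phenoxy]-1-[2-hydroxy-4-(methoxymethoxy)-3,5-bis(3-methylbut-2-en-1-yl)phenyl]ethan-1-one | COCOc1ccc(OCC(=O)c2cc(CC=C(C)C)c(OCOC)c(CC=C(C)C)c2O)c(OCOC)c1 | intermediate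
22 | 2-[2,4-bis(methoxymethoxy)phenoxy]-3-(dimethylamino)-1-[2-hydroxy-4-(methoxymethoxy)-3,5-bis(3-methylbut-2-en-1-yl)phenyl]prop-2-en-1-one (alkene geometry not controlled, not isolated) | COCOc1ccc(OC(=CN(C)C)C(=O)c2cc(CC=C(C)C)c(OCOC)c(CC=C(C)C)c2O)c(OCOC)c1 | intermediate
23 | 3-[2,4-bis(methoxymethoxy)phenoxy]-7-(methoxymethoxy)-6,8-bis(3-methylbut-2-en-1-yl)-4H-chromen-4-one | COCOc1ccc(Oc2coc3c(CC=C(C)C)c(OCOC)c(CC=C(C)C)cc3c2=O)c(OCOC)c1 | intermediate
24 | eryvarin F, 3-(2,4-dihydroxyphenoxy)-7-hydroxy-6,8-bis(3-methylbut-2-en-1-yl)-4H-chromen-4-one | CC(C)=CCc1cc2c(=O)c(Oc3ccc(O)cc3O)coc2c(CC=C(C)C)c1O | target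

## Step count and least certain steps

Total: 13 steps. Longest linear sequence: 9 steps (steps 2, 3, 4, 5, 6, 7, 11, 12, 13, from 4 to 24). The side branches are step 1 (joining at step 4) and steps 8–10 (joining at step 11).

**Step 6 (key step).** The cyclisation may stall because base removes the more acidic C6 proton and leaves the unreactive ketoaldehyde enolate. The formyl carbon may be lost by retro-Claisen cleavage if nucleophiles are present. An enol oxygen may add to C8a with opening of the dioxinone. The fallback sets out from 8 and never frees the aldehyde. Me3SiOTf and Et3N in CH2Cl2 at −78 °C should convert the ketone of 8 into the trimethylsilyl dienol ether F1. Further Me3SiOTf then ionises the acetal to an oxocarbenium ion, which C4a attacks in an intramolecular vinylogous Mukaiyama aldol reaction to give the 5-methoxy ketone F2. DBU then eliminates methanol and aromatises, and the route is rejoined at 11.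

**Step 4.** Proton transfer from the branched acyl imidazolide to the hindered secondary dienolate may outrun C–C bond formation; enolisation of 7 would be followed by loss of methoxide, and 3 would simply be returned. The fallback sets out from 1 and 7. The unhindered dienolate of 1 (LiN(SiMe3)2, THF, −78 °C) is acylated by 7 to the keto-dioxinone F3, whose doubly activated methylene is then C-prenylated with 2 (K2CO3, acetone; if O-alkylation interferes, a Tsuji–Trost prenylation with the zerovalent palladium complex Pd(PPh3)4). The route is rejoined at 8.

**Step 11.** Dianion formation may be incomplete, or the dianion may act only as a base, and addition to the electron-rich acylal carbonyl may be slow, so that 12 is recovered. The fallback sets out from 16 and 12. Phenol 16 is alkylated with allyl bromoacetate F4 (K2CO3, DMF) to allyl [2,4-bis(methoxymethoxy)phenoxy]acetate F5. The lithium enolate of F5 (LiN(SiMe3)2, two equivalents, THF, −78 °C) is acylated by 12 to the allyl beta-keto ester F6. Deallylation and decarboxylation under neutral conditions with Pd(PPh3)4 (zerovalent palladium) and morpholine then rejoin the route at 21.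

**Step 5.** Unmasking may be accompanied by acid-promoted heterocyclisation of the tricarbonyl chain or by slow hydration of a prenyl alkene, and the crude aldehyde may decompose on standing. The fallback sets out from 3 and brings in the formyl carbon last, under basic conditions. 5-Methylhex-4-enoic acid F7 is activated with CDI to its imidazolide F8, which acylates the dienolate of 3 as in step 4 to the keto-dioxinone F9. The dianion of F9 (LiN(iPr)2, 2.2 equiv, THF, −78 °C) is formylated at the terminal methylene with ethyl formate, and careful neutralisation rejoins the route at 9.

**Step 1.** Alkylation at the ring alpha carbon, double alkylation and self-condensation of the dienolate may compete with gamma alkylation. The fallback sets out from commercial 5-methylhex-4-enoic acid F7 in place of 1 and 2. Acylation of Meldrum's acid (DCC, DMAP, CH2Cl2) gives the acyl Meldrum's acid F10, and heating F10 with acetone in toluene generates the acylketene, which is trapped as the dioxinone. The route is rejoined at 3.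

## Further compounds

F1 | step 6 | 6-[4,4-dimethoxy-1,3-bis(3-methylbut-2-en-1-yl)-2-(trimethylsilyloxy)but-1-en-1-yl]-2,2-dimethyl-4H-1,3-dioxin-4-one | COC(OC)C(CC=C(C)C)C(O[Si](C)(C)C)=C(CC=C(C)C)C1=CC(=O)OC(C)(C)O1
F2 | step 6 | 5-methoxy-2,2-dimethyl-6,8-bis(3-methylbut-2-en-1-yl)-5,6-dihydro-4H-1,3-benzodioxine-4,7(8H)-dione (drawn as the dioxinone tautomer) | COC1C(CC=C(C)C)C(=O)C(CC=C(C)C)C2=C1C(=O)OC(C)(C)O2
F3 | step 4 | 6-[4,4-dimethoxy-3-(3-methylbut-2-en-1-yl)-2-oxobutyl]-2,2-dimethyl-4H-1,3-dioxin-4-one | COC(OC)C(CC=C(C)C)C(=O)CC1=CC(=O)OC(C)(C)O1
F4 | step 11 | allyl bromoacetate | C=CCOC(=O)CBr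
F5 | step 11 | allyl [2,4-bis(methoxymethoxy)phenoxy]acetate | C=CCOC(=O)COc1ccc(OCOC)cc1OCOC
F6 | step 11 | allyl 2-[2,4-bis(methoxymethoxy)phenoxy]-3-[2-hydroxy-4-(methoxymethoxy)-3,5-bis(3-methylbut-2-en-1-yl)phenyl]-3-oxopropanoate | C=CCOC(=O)C(Oc1ccc(OCOC)cc1OCOC)C(=O)c1cc(CC=C(C)C)c(OCOC)c(CC=C(C)C)c1O
F7 | step 5 | 5-methylhex-4-enoic acid | CC(C)=CCCC(=O)O
F8 | step 5 | 1-(5-methylhex-4-enoyl)-1H-imidazole | CC(C)=CCCC(=O)n1ccnc1
F9 | step 5 | 2,2-dimethyl-6-[6-methyl-1-(3-methylbut-2-en-1-yl)-2-oxohept-5-en-1-yl]-4H-1,3-dioxin-4-one | CC(C)=CCCC(=O)C(CC=C(C)C)C1=CC(=O)OC(C)(C)O1
F10 | step 1 | 5-(1-hydroxy-5-methylhex-4-en-1-ylidene)-2,2-dimethyl-1,3-dioxane-4,6-dione | CC(C)=CCCC(O)=C1C(=O)OC(C)(C)OC1=O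
A1 | alternative 1 | 3-[2,4-bis(methoxymethoxy)phenoxy]-7-hydroxy-6,8-bis(3-methylbut-2-en-1-yl)-4H-chromen-4-one | CC(C)=CCc1cc2c(=O)c(Oc3ccc(OCOC)cc3OCOC)coc2c(CC=C(C)C)c1O
A2 | alternative 1 | 3-[2,4-bis(methoxymethoxy)phenoxy]-7-hydroxy-6,8-di(prop-2-en-1-yl)-4H-chromen-4-one | C=CCc1cc2c(=O)c(Oc3ccc(OCOC)cc3OCOC)coc2c(CC=C)c1O
A3 | alternative 1 | 2-methylbut-2-ene | CC=C(C)C
A4 | alternative 2 | 2,4-bis(3-methylbut-2-en-1-yl)-3-[tri(propan-2-yl)silyloxy]phenol | Oc1ccc(CC=C(C)C)c(O[Si](C(C)C)(C(C)C)C(C)C)c1CC=C(C)C
A5 | alternative 2 | 2-(3-methylbut-2-en-1-yl)cyclobut-2-en-1-one | CC(C)=CCC1=CCC1=O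
A6 | alternative 2 | [(5-methylhex-4-en-1-yn-1-yl)oxy]tri(propan-2-yl)silane | CC(C)=CCC#CO[Si](C(C)C)(C(C)C)C(C)C
A7 | alternative 3 | 2-[2,4-bis(methoxymethoxy)phenoxy]-1-[2,4-dihydroxy-3,5-bis(3-methylbut-2-en-1-yl)phenyl]ethan-1-one | CC(C)=CCc1cc(C(=O)COc2ccc(OCOC)cc2OCOC)c(O)c(CC=C(C)C)c1O
A8 | alternative 3 | 1-methoxy-2,4-bis(3-methylbut-2-en-1-yl)-1,3-bis(trimethylsilyloxy)buta-1,3-diene (geometry not specified) | COC(O[Si](C)(C)C)=C(CC=C(C)C)C(O[Si](C)(C)C)=CCC=C(C)C
A9 | alternative 3 | 1-[2,4-bis(methoxymethoxy)phenoxy]but-3-yn-2-one | C#CC(=O)COc1ccc(OCOC)cc1OCOC
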